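**Retrosynthetic overview**
1. The diosphenol comes last, by double Swern oxidation of a ring A 2,3-diol; the 7β-acetate comes from a C7 ketone by electron-transfer reduction and acetylation.
2. Ring A (C4–C5 bond, C5 quaternary centre, exocyclic methylene, cis fusion) is closed by a palladium-catalysed reductive Heck cyclisation of a 2-bromoallylic tether onto a ring B 3-methylcyclohexenone, itself made by a 1,3-carbonyl transposition.
3. The C9–C11 and C10–C1 bonds are made in one copper-catalysed three-component union of (R)-3,4-dimethylcyclohexenone, a B-alkyl-9-BBN carrying C11–C16 and a C1–C4/C18 aldehyde; C10 is then set by dehydration and conjugate reduction.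
4. Fragments: the enone from 4-methylcyclohexanone (chiral lithium amide), the side chain from crotonyl chloride and vinylmagnesium bromide (oxazolidinone auxiliary), the aldehyde from acrolein and allyl alcohol (alkoxyallylboration).
5. Ring order: ring B is a preformed cyclohexane throughout; ring A is formed last on it.

Assumption: clerodane numbering is used for all intermediates (C1–C10 decalin, C11–C15 side chain with C16 on C13, C17 on C8, C18 = exocyclic CH2 on C4, C19 on C5, C20 on C9), and α/β refer to the usual drawing (ring A left, C10 at the top of the fusion, β toward the viewer), in which the target has 10β-H, 19β-CH3, 20α-CH3, 17α-CH3, 7β-OAc and C11 β.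

**Route**

Step 1
Reactants: 1 4-methylcyclohexanone
Product: 2 (R)-trimethyl[(4-methylcyclohex-1-en-1-yl)oxy]silane
Conditions: (S,S)-bis(1-phenylethyl)amine, n-BuLi, THF, −78 °C; then TMSCl and 1 (internal quench), −78 °C
Reagents that add atoms: chlorotrimethylsilane, C[Si](C)(C)Cl
Why: enantioselective deprotonation (desymmetrisation by a chiral lithium amide) removes one of the two enantiotopic α-hydrogens and silylation in the flask fixes C8 as R (about 88% ee expected, the minor antipode being removed later as a separable diastereomer once the enantiopure fragments are attached).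

Step 2
Reactants: 2 (R)-trimethyl[(4-methylcyclohex-1-en-1-yl)oxy]silane
Product: 3 (R)-4-methylcyclohex-2-en-1-one
Conditions: Pd(OAc)2 (10 mol %), O2 (1 atm), DMSO, 25 °C
Reagents that add atoms: none
Why: Saegusa–Ito oxidation (palladium enolate, β-hydride elimination) places the double bond on the side fixed in step 1 and does not touch C8.

Step 3
Reactants: 3 (R)-4-methylcyclohex-2-en-1-one
Product: 4 trimethyl{[(3S,4R)-3,4-dimethylcyclohex-1-en-1-yl]oxy}silane
Conditions: MeMgBr, CuBr·SMe2 (5 mol %), TMSCl, THF, −78 °C; then Et3N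
Reagents that add atoms: methylmagnesium bromide, C[Mg]Br; chlorotrimethylsilane, C[Si](C)(C)Cl
Why: copper-catalysed conjugate addition with silyl trapping gives the regiodefined enol ether, the methyl entering trans to the C8 methyl (this new centre is erased in step 4).

Step 4
Reactants: 4 trimethyl{[(3S,4R)-3,4-dimethylcyclohex-1-en-1-yl]oxy}silane
Product: 5 (R)-3,4-dimethylcyclohex-2-en-1-one
Conditions: Pd(OAc)2 (10 mol %), O2 (1 atm), DMSO, 25 °C
Reagents that add atoms: none
Why: a second Saegusa–Ito oxidation regenerates the enone with the new methyl (C20) on the β-carbon while C8 stays R.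

Step 5
Reactants: 6 (E)-but-2-enoyl chloride
Product: 7 4-benzyl-3-[(E)-but-2-enoyl]oxazolidin-2-one
Conditions: enantiopure 4-benzyloxazolidin-2-one of the sense that gives (S)-10, n-BuLi, THF, −78 °C; then 6, −78 → 0 °C
Reagents that add atoms: 4-benzyloxazolidin-2-one, O=C1NC(Cc2ccccc2)CO1
Why: N-acylation of the lithiated oxazolidinone attaches the Evans auxiliary and creates no new stereocentre.

Step 6
Reactants: 7 4-benzyl-3-[(E)-but-2-enoyl]oxazolidin-2-one; 8 vinylmagnesium bromide
Product: 9 4-benzyl-3-[(S)-3-methylpent-4-enoyl]oxazolidin-2-one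
Conditions: CuBr·SMe2 (1.2 equiv), THF–Me2S, −78 → −30 °C
Reagents that add atoms: none
Why: auxiliary-controlled conjugate addition of the vinylcopper reagent to the magnesium-chelated s-cis enoyl imide, from the face opposite the benzyl group, sets the future C13 (S here, R in the target after the priority change on chain extension).

Step 7
Reactants: 9 4-benzyl-3-[(S)-3-methylpent-4-enoyl]oxazolidin-2-one
Product: 10 methyl (S)-3-methylpent-4-enoate
Conditions: NaOMe (cat.), MeOH, 0 °C
Reagents that add atoms: methanol, CO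
Why: methanolysis (transesterification at the exocyclic imide carbonyl) releases the methyl ester and the recoverable auxiliary without touching C13.

Step 8
Reactants: 11 acrolein
Product: 13 2-bromoacrolein, via 2,3-dibromopropanal 12 (not isolated)
Conditions: Br2, CH2Cl2, 0 °C; then Et3N, 0 °C
Reagents that add atoms: bromine, BrBr
Why: bromine addition to the alkene followed by E1cB dehydrobromination of the α-hydrogen gives the α-bromo enal.

Step 9
Reactants: 14 allyl alcohol
Product: 15 allyl methoxymethyl ether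
Conditions: MOMCl, i-Pr2NEt, CH2Cl2, 0 → 25 °C
Reagents that add atoms: chloromethyl methyl ether, COCCl
Why: O-alkylation (MOM ether formation) gives the precursor of the γ-alkoxyallyl nucleophile.

Step 10
Reactants: 13 2-bromoacrolein; 15 allyl methoxymethyl ether
Product: 18 (3R,4S)-2-bromo-4-(methoxymethoxy)hexa-1,5-dien-3-ol, via (Z)-3-(methoxymethoxy)allyllithium 16 (not isolated), via (Z)-3-(methoxymethoxy)allyl-B(Ipc)2 17 (not isolated)
Conditions: 15, s-BuLi, THF, −78 °C; (+)-Ipc2BOMe; BF3·OEt2; then 13, −78 °C; NaOH, H2O2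
Reagents that add atoms: none
Why: Brown (Z)-γ-alkoxyallylboration through a closed chair transition state gives the syn 1,2-diol monoether by 1,2-addition to the enal, the isopinocampheyl groups fixing the absolute sense (both carbinol centres are temporary and are oxidised away in step 23, so the antipodal reagent would serve equally).

Step 11
Reactants: 18 (3R,4S)-2-bromo-4-(methoxymethoxy)hexa-1,5-dien-3-ol
Product: 19 (3R,4S)-2-bromo-3,4-bis(methoxymethoxy)hexa-1,5-diene
Conditions: MOMCl, i-Pr2NEt, CH2Cl2, 0 → 25 °C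
Reagents that add atoms: chloromethyl methyl ether, COCCl
Why: MOM ether formation protects the second hydroxyl with a group that survives amide bases, organocerium, chromate and palladium.

Step 12
Reactants: 19 (3R,4S)-2-bromo-3,4-bis(methoxymethoxy)hexa-1,5-diene
Product: 21 (2R,3R)-4-bromo-2,3-bis(methoxymethoxy)pent-4-enal, via secondary ozonide 20 (not isolated)
Conditions: O3 (1.0 equiv, Sudan Red 7B end point), CH2Cl2, −78 °C; then PPh3, −78 → 25 °C
Reagents that add atoms: ozone, [O-][O+]=O
Why: chemoselective ozonolysis, the monosubstituted vinyl group reacting far faster with electrophilic ozone than the bromine-deactivated 2-bromoalkene, unveils the aldehyde (used at once).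

Step 13
Reactants: 10 methyl (S)-3-methylpent-4-enoate; 5 (R)-3,4-dimethylcyclohex-2-en-1-one; 21 (2R,3R)-4-bromo-2,3-bis(methoxymethoxy)pent-4-enal
Product: 25 methyl (3R)-5-{(1S,6R)-2-[(2S,3R)-4-bromo-1-hydroxy-2,3-bis(methoxymethoxy)pent-4-en-1-yl]-1,6-dimethyl-3-oxocyclohexyl}-3-methylpentanoate, via B-alkyl-9-BBN 22 (not isolated), via 9-BBN enol borinate 23 (not isolated), via 9-BBN aldolate 24 (not isolated)
Conditions: 10, 9-BBN-H, THF, 0 → 25 °C; then 5, (IMes)CuCl (10 mol %; IMes = 1,3-dimesitylimidazol-2-ylidene), NaOt-Bu (10 mol %), toluene–THF, 40 °C; then 21, −78 → 0 °C; aq. NH4Cl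
Reagents that add atoms: none
Why: Proposed new method: a monovalent copper alkoxide should take the primary alkyl group from the B-alkyl-9-BBN by alkoxide-assisted transmetalation, the alkylcopper should add 1,4 to the boron-activated enone on the face anti to the C8 methyl (forming the C9–C11 bond and the C9 quaternary centre with the side chain β and C20 α), and the copper enolate should return copper to the cycle by B–O bond formation with the next B-alkyl-9-BBN, releasing the regiodefined enol borinate that is captured by the aldehyde in a boron aldol addition (C10–C1 bond); the closest known reactions are copper-catalysed conjugate additions of alkyl-9-BBN reagents to chelating enones, copper–NHC-catalysed quaternary-centre-forming conjugate additions of alkylaluminium and Grignard reagents to 3-methylcyclohexenones, and the uncatalysed 1,4-addition of trialkylboranes to vinyl ketones with aldol capture of the boron enolate, and the new centres at C1 and C10 are left as a mixture because both are erased in steps 14 and 15.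

Step 14
Reactants: 25 methyl (3R)-5-{(1S,6R)-2-[(2S,3R)-4-bromo-1-hydroxy-2,3-bis(methoxymethoxy)pent-4-en-1-yl]-1,6-dimethyl-3-oxocyclohexyl}-3-methylpentanoate
Product: 27 methyl (3R)-5-{(1S,6R)-2-[(2S,3R)-4-bromo-2,3-bis(methoxymethoxy)pent-4-en-1-ylidene]-1,6-dimethyl-3-oxocyclohexyl}-3-methylpentanoate, via C1 mesylate 26 (not isolated)
Conditions: MsCl, Et3N (4 equiv), DMAP (cat.), CH2Cl2, 0 → 25 °C
Reagents that add atoms: none
Why: mesylation and E1cB elimination of the β-mesyloxy ketone complete an aldol condensation to the exocyclic enone (E/Z mixture), which makes C10 trigonal so that it can be set by protonation.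

Step 15
Reactants: 27 methyl (3R)-5-{(1S,6R)-2-[(2S,3R)-4-bromo-2,3-bis(methoxymethoxy)pent-4-en-1-ylidene]-1,6-dimethyl-3-oxocyclohexyl}-3-methylpentanoate
Product: 28 methyl (3R)-5-{(1S,2R,6R)-2-[(2S,3R)-4-bromo-2,3-bis(methoxymethoxy)pent-4-en-1-yl]-1,6-dimethyl-3-oxocyclohexyl}-3-methylpentanoate
Conditions: [(Ph3P)CuH]6 (5 mol %), PhMe2SiH, t-BuOH, toluene, 0 °C
Reagents that add atoms: none
Why: copper hydride conjugate reduction delivers hydride to C1 and the copper enolate is protonated by t-BuOH from the β face, anti to the pseudoaxial C20 methyl on the neighbouring quaternary carbon and clear of the equatorial C17 methyl, which sets C10 (10β-H, tether α) while esters, acetals and the alkenyl bromide are inert.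

Step 16
Reactants: 28 methyl (3R)-5-{(1S,2R,6R)-2-[(2S,3R)-4-bromo-2,3-bis(methoxymethoxy)pent-4-en-1-yl]-1,6-dimethyl-3-oxocyclohexyl}-3-methylpentanoate
Product: 30 methyl (3R)-5-{(1S,2R,6R)-6-[(2S,3R)-4-bromo-2,3-bis(methoxymethoxy)pent-4-en-1-yl]-1,2-dimethyl-5-oxocyclohex-3-en-1-yl}-3-methylpentanoate, via lithium enolate 29 (not isolated)
Conditions: lithium diisopropylamide (1.05 equiv), THF, −78 °C; then PhS(Cl)=N-t-Bu, −78 °C
Reagents that add atoms: none
Why: kinetic deprotonation at the unhindered C6 methylene (the ketone being far more acidic than the ester) followed by Mukaiyama dehydrogenation with the sulfinimidoyl chloride gives the C6–C7 enone at −78 °C without enolising C10.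

Step 17
Reactants: 30 methyl (3R)-5-{(1S,2R,6R)-6-[(2S,3R)-4-bromo-2,3-bis(methoxymethoxy)pent-4-en-1-yl]-1,2-dimethyl-5-oxocyclohex-3-en-1-yl}-3-methylpentanoate
Product: 31 methyl (3R)-5-{(1S,2R,6R)-6-[(2S,3R)-4-bromo-2,3-bis(methoxymethoxy)pent-4-en-1-yl]-5-hydroxy-1,2,5-trimethylcyclohex-3-en-1-yl}-3-methylpentanoate
Conditions: MeLi, CeCl3, THF, −78 °C
Reagents that add atoms: methyllithium, [Li]C
Why: organocerium 1,2-addition to the enone carbonyl introduces C19 chemoselectively over the methyl ester and without enolisation, the new C5 carbinol centre (either epimer) being erased in step 18.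

Step 18
Reactants: 31 methyl (3R)-5-{(1S,2R,6R)-6-[(2S,3R)-4-bromo-2,3-bis(methoxymethoxy)pent-4-en-1-yl]-5-hydroxy-1,2,5-trimethylcyclohex-3-en-1-yl}-3-methylpentanoate
Product: 32 methyl (3R)-5-{(1R,2S,6S)-2-[(2S,3R)-4-bromo-2,3-bis(methoxymethoxy)pent-4-en-1-yl]-1,3,6-trimethyl-5-oxocyclohex-3-en-1-yl}-3-methylpentanoate
Conditions: pyridinium chlorochromate [C5H5NH][CrO3Cl], 4 Å molecular sieves, CH2Cl2, 25 °C
Reagents that add atoms: pyridinium chlorochromate, [O-][Cr](=O)(=O)Cl.c1cc[nH+]cc1
Why: Dauben–Michno oxidative 1,3-transposition (chromate ester, [3,3] shift, oxidation) moves the oxygen to C7 and leaves the methyl on the enone β-carbon C5, giving the acceptor for ring closure.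

Step 19
Reactants: 32 methyl (3R)-5-{(1R,2S,6S)-2-[(2S,3R)-4-bromo-2,3-bis(methoxymethoxy)pent-4-en-1-yl]-1,3,6-trimethyl-5-oxocyclohex-3-en-1-yl}-3-methylpentanoate
Product: 33 methyl (2S,3S,5S,8S,9R,10R,13R)-2,3-bis(methoxymethoxy)-7-oxoclerod-4(18)-en-15-oate
Conditions: Pd(OAc)2 (10 mol %), PPh3 (25 mol %), HCO2Na, Bu4NCl, DMF, 80 °C
Reagents that add atoms: none
Why: reductive Heck cyclisation (oxidative addition of the alkenyl bromide to zerovalent palladium, 6-exo carbopalladation of the enone at C5, formate reduction of the palladium enolate, which has no β-hydrogen to lose) forms the C4–C5 bond, and because the tether is α on C10 it can reach only the α face of C5, so C19 ends β and the decalin is cis-fused.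

Step 20
Reactants: 33 methyl (2S,3S,5S,8S,9R,10R,13R)-2,3-bis(methoxymethoxy)-7-oxoclerod-4(18)-en-15-oate
Product: 34 methyl (2S,3S,5S,7S,8S,9R,10R,13R)-7-hydroxy-2,3-bis(methoxymethoxy)clerod-4(18)-en-15-oate
Conditions: SmI2, HMPA, i-PrOH, THF, 0 °C
Reagents that add atoms: none
Why: electron-transfer (ketyl) reduction gives the thermodynamically preferred equatorial 7β-alcohol, because an α-oxygen would be syn-axial to both C4 and C20, whereas hydride reagents would attack from the open β face and give the 7α-epimer; esters, acetals and the alkene are not reduced.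

Step 21
Reactants: 34 methyl (2S,3S,5S,7S,8S,9R,10R,13R)-7-hydroxy-2,3-bis(methoxymethoxy)clerod-4(18)-en-15-oate
Product: 35 methyl (2S,3S,5S,7S,8S,9R,10R,13R)-7-acetoxy-2,3-bis(methoxymethoxy)clerod-4(18)-en-15-oate
Conditions: Ac2O, pyridine, DMAP (cat.), CH2Cl2, 25 °C
Reagents that add atoms: acetic anhydride, CC(=O)OC(C)=O
Why: DMAP-catalysed acylation of the equatorial secondary alcohol installs the acetate with retention at C7.

Step 22
Reactants: 35 methyl (2S,3S,5S,7S,8S,9R,10R,13R)-7-acetoxy-2,3-bis(methoxymethoxy)clerod-4(18)-en-15-oate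
Product: 36 methyl (2S,3S,5S,7S,8S,9R,10R,13R)-7-acetoxy-2,3-dihydroxyclerod-4(18)-en-15-oate
Conditions: ZnBr2, n-PrSH, CH2Cl2, 0 °C
Reagents that add atoms: none
Why: Lewis-acid-assisted thiolysis of the MOM acetals (transacetalisation to the O,S-acetal) frees both hydroxyls within minutes under conditions that spare the acetate, the methyl ester and the exocyclic alkene.

Step 23
Reactants: 36 methyl (2S,3S,5S,7S,8S,9R,10R,13R)-7-acetoxy-2,3-dihydroxyclerod-4(18)-en-15-oate
Product: 38 methyl (5S,7S,8S,9R,10R,13R)-7-acetoxy-2-hydroxy-3-oxocleroda-1,4(18)-dien-15-oate, via 2,3-diketone 37 (not isolated)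
Conditions: (COCl)2, DMSO, CH2Cl2, −78 °C; then Et3N, −78 → 0 °C
Reagents that add atoms: none
Why: double Swern oxidation of the vicinal diol gives the 2,3-dione, which enolises toward C1 (the only α-hydrogens, C4 carrying the exocyclic methylene) to the conjugated diosphenol without touching any stereocentre.

**Compound list**
1 | 4-methylcyclohexanone | CC1CCC(=O)CC1 | starting material
2 | (R)-trimethyl[(4-methylcyclohex-1-en-1-yl)oxy]silane | C[C@@H]1CCC(O[Si](C)(C)C)=CC1 | intermediate
3 | (R)-4-methylcyclohex-2-en-1-one | C[C@@H]1CCC(=O)C=C1 | intermediate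
4 | trimethyl{[(3S,4R)-3,4-dimethylcyclohex-1-en-1-yl]oxy}silane (trans) | C[C@@H]1CCC(O[Si](C)(C)C)=C[C@H]1C | intermediate
5 | (R)-3,4-dimethylcyclohex-2-en-1-one | C[C@@H]1CCC(=O)C=C1C | intermediate
6 | (E)-but-2-enoyl chloride | C/C=C/C(Cl)=O | starting material
7 | 4-benzyl-3-[(E)-but-2-enoyl]oxazolidin-2-one (one enantiomer; the SMILES of 7, 9 and the free auxiliary omit the configuration of the oxazolidinone stereocentre) | C/C=C/C(=O)N1C(Cc2ccccc2)COC1=O | intermediate
8 | vinylmagnesium bromide | C=C[Mg]Br | starting material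
9 | 4-benzyl-3-[(S)-3-methylpent-4-enoyl]oxazolidin-2-one | C=C[C@@H](C)CC(=O)N1C(Cc2ccccc2)COC1=O | intermediate
10 | methyl (S)-3-methylpent-4-enoate | C=C[C@@H](C)CC(=O)OC | intermediate
11 | acrolein | C=CC=O | starting material
12 | 2,3-dibromopropanal (racemic, not isolated) | O=CC(Br)CBr | intermediate
13 | 2-bromoacrolein | C=C(Br)C=O | intermediate
14 | allyl alcohol | C=CCO | starting material
15 | allyl methoxymethyl ether | C=CCOCOC | intermediate
16 | (Z)-3-(methoxymethoxy)allyllithium (not isolated) | [Li]C/C=C\OCOC | intermediate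
17 | [(Z)-3-(methoxymethoxy)allyl]diisopinocampheylborane, Ipc groups of the (−)-α-pinene series (not isolated) | COCO/C=C\CB([C@H]1C[C@H]2C[C@@H]([C@@H]1C)C2(C)C)[C@H]1C[C@H]2C[C@@H]([C@@H]1C)C2(C)C | intermediate
18 | (3R,4S)-2-bromo-4-(methoxymethoxy)hexa-1,5-dien-3-ol | C=C(Br)[C@H](O)[C@@H](OCOC)C=C | intermediate
19 | (3R,4S)-2-bromo-3,4-bis(methoxymethoxy)hexa-1,5-diene | C=C(Br)[C@H](OCOC)[C@@H](OCOC)C=C | intermediate
20 | secondary ozonide (1,2,4-trioxolane) from the vinyl group of 19, other centres as in 19, mixture at the ring carbon (not isolated) | C=C(Br)[C@H](OCOC)[C@@H](OCOC)C1OCOO1 | intermediate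
21 | (2R,3R)-4-bromo-2,3-bis(methoxymethoxy)pent-4-enal | O=C[C@H](OCOC)[C@@H](OCOC)C(Br)=C | intermediate
22 | methyl (R)-5-(9-borabicyclo[3.3.1]nonan-9-yl)-3-methylpentanoate (not isolated) | COC(=O)C[C@H](C)CCB1C2CCCC1CCC2 | intermediate
23 | methyl (3R)-5-{(1S,6R)-3-[(9-borabicyclo[3.3.1]nonan-9-yl)oxy]-1,6-dimethylcyclohex-2-en-1-yl}-3-methylpentanoate (not isolated) | C[C@@H]1CCC(OB2C3CCCC2CCC3)=C[C@@]1(C)CC[C@@H](C)CC(=O)OC | intermediate
24 | O-(9-borabicyclo[3.3.1]nonan-9-yl) borinate of 25 at the new C1 oxygen, mixture at C1 and C10 (not isolated) | C[C@@H]1CCC(=O)C(C(OB2C3CCCC2CCC3)[C@H](OCOC)[C@@H](OCOC)C(Br)=C)[C@@]1(C)CC[C@@H](C)CC(=O)OC | intermediate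
25 | methyl (3R)-5-{(1S,6R)-2-[(2S,3R)-4-bromo-1-hydroxy-2,3-bis(methoxymethoxy)pent-4-en-1-yl]-1,6-dimethyl-3-oxocyclohexyl}-3-methylpentanoate, mixture at C1 and C10 | C[C@@H]1CCC(=O)C(C(O)[C@H](OCOC)[C@@H](OCOC)C(Br)=C)[C@@]1(C)CC[C@@H](C)CC(=O)OC | intermediate
26 | C1 methanesulfonate of 25 (not isolated) | C[C@@H]1CCC(=O)C(C(OS(C)(=O)=O)[C@H](OCOC)[C@@H](OCOC)C(Br)=C)[C@@]1(C)CC[C@@H](C)CC(=O)OC | intermediate
27 | methyl (3R)-5-{(1S,6R)-2-[(2S,3R)-4-bromo-2,3-bis(methoxymethoxy)pent-4-en-1-ylidene]-1,6-dimethyl-3-oxocyclohexyl}-3-methylpentanoate, E/Z mixture at C10=C1 | C[C@@H]1CCC(=O)C(=C[C@H](OCOC)[C@@H](OCOC)C(Br)=C)[C@@]1(C)CC[C@@H](C)CC(=O)OC | intermediate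
28 | methyl (3R)-5-{(1S,2R,6R)-2-[(2S,3R)-4-bromo-2,3-bis(methoxymethoxy)pent-4-en-1-yl]-1,6-dimethyl-3-oxocyclohexyl}-3-methylpentanoate (10β-H, 20α-CH3, 17α-CH3) | C[C@@H]1CCC(=O)[C@H](C[C@H](OCOC)[C@@H](OCOC)C(Br)=C)[C@@]1(C)CC[C@@H](C)CC(=O)OC | intermediate
29 | lithium enolate of 28 (C5–OLi, C5=C6) (not isolated) | C[C@@H]1CC=C(O[Li])[C@H](C[C@H](OCOC)[C@@H](OCOC)C(Br)=C)[C@@]1(C)CC[C@@H](C)CC(=O)OC | intermediate
30 | methyl (3R)-5-{(1S,2R,6R)-6-[(2S,3R)-4-bromo-2,3-bis(methoxymethoxy)pent-4-en-1-yl]-1,2-dimethyl-5-oxocyclohex-3-en-1-yl}-3-methylpentanoate | C[C@@H]1C=CC(=O)[C@H](C[C@H](OCOC)[C@@H](OCOC)C(Br)=C)[C@@]1(C)CC[C@@H](C)CC(=O)OC | intermediate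
31 | methyl (3R)-5-{(1S,2R,6R)-6-[(2S,3R)-4-bromo-2,3-bis(methoxymethoxy)pent-4-en-1-yl]-5-hydroxy-1,2,5-trimethylcyclohex-3-en-1-yl}-3-methylpentanoate, either epimer at the carbinol carbon C5 | C[C@@H]1C=CC(C)(O)[C@H](C[C@H](OCOC)[C@@H](OCOC)C(Br)=C)[C@@]1(C)CC[C@@H](C)CC(=O)OC | intermediate
32 | methyl (3R)-5-{(1R,2S,6S)-2-[(2S,3R)-4-bromo-2,3-bis(methoxymethoxy)pent-4-en-1-yl]-1,3,6-trimethyl-5-oxocyclohex-3-en-1-yl}-3-methylpentanoate | C[C@@H]1C(=O)C=C(C)[C@H](C[C@H](OCOC)[C@@H](OCOC)C(Br)=C)[C@@]1(C)CC[C@@H](C)CC(=O)OC | intermediate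
33 | methyl (2S,3S,5S,8S,9R,10R,13R)-2,3-bis(methoxymethoxy)-7-oxoclerod-4(18)-en-15-oate (cis-decalin, 2β,3α-di-O) | C=C1[C@H](OCOC)[C@@H](OCOC)C[C@@H]2[C@@](C)(CC[C@@H](C)CC(=O)OC)[C@H](C)C(=O)C[C@]12C | intermediate
34 | methyl (2S,3S,5S,7S,8S,9R,10R,13R)-7-hydroxy-2,3-bis(methoxymethoxy)clerod-4(18)-en-15-oate (7β-OH) | C=C1[C@H](OCOC)[C@@H](OCOC)C[C@@H]2[C@@](C)(CC[C@@H](C)CC(=O)OC)[C@H](C)[C@@H](O)C[C@]12C | intermediate
35 | methyl (2S,3S,5S,7S,8S,9R,10R,13R)-7-acetoxy-2,3-bis(methoxymethoxy)clerod-4(18)-en-15-oate | C=C1[C@H](OCOC)[C@@H](OCOC)C[C@@H]2[C@@](C)(CC[C@@H](C)CC(=O)OC)[C@H](C)[C@@H](OC(C)=O)C[C@]12C | intermediate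
36 | methyl (2S,3S,5S,7S,8S,9R,10R,13R)-7-acetoxy-2,3-dihydroxyclerod-4(18)-en-15-oate | C=C1[C@H](O)[C@@H](O)C[C@@H]2[C@@](C)(CC[C@@H](C)CC(=O)OC)[C@H](C)[C@@H](OC(C)=O)C[C@]12C | intermediate
37 | methyl (5S,7S,8S,9R,10R,13R)-7-acetoxy-2,3-dioxoclerod-4(18)-en-15-oate (not isolated) | C=C1C(=O)C(=O)C[C@@H]2[C@@](C)(CC[C@@H](C)CC(=O)OC)[C@H](C)[C@@H](OC(C)=O)C[C@]12C | intermediate
38 | methyl (5S,7S,8S,9R,10R,13R)-7-acetoxy-2-hydroxy-3-oxocleroda-1,4(18)-dien-15-oate (CNP0180040.1) | C=C1C(=O)C(O)=C[C@@H]2[C@@](C)(CC[C@@H](C)CC(=O)OC)[C@H](C)[C@@H](OC(C)=O)C[C@]12C | target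

**Step count**
Total: 23 steps. Longest linear sequence: 15 steps (steps 1–4 then 13–23; the path 8, 10, 11, 12 then 13–23 is equally long), which is 15/23 of the total.

**Steps most likely to fail, with fallbacks**

Step 13, the proposed copper-catalysed alkylboration–aldol union, may fail because a neutral alkylcopper can be too sluggish toward a β,β-disubstituted enone. The fallback uses known chemistry and sets out from 10 and 5. Hydrozirconation of 10 with Cp2Zr(H)Cl gives the alkylzirconocene methyl (S)-5-[chlorobis(cyclopentadienyl)zirconio]-3-methylpentanoate F1. F1 is added to 5 under the established copper-catalysed conjugate addition of alkylzirconocenes to 3-methylcyclohexenones (CuCl, AgNTf2, a phosphoramidite ligand matched to the substrate bias, TMSCl, Et2O), giving the silyl enol ether methyl (3R)-5-{(1S,6R)-1,6-dimethyl-3-[(trimethylsilyl)oxy]cyclohex-2-en-1-yl}-3-methylpentanoate F2. A BF3·OEt2-mediated Mukaiyama aldol addition of F2 to 21 (CH2Cl2, −78 °C) then comes back to the route at 25.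

Step 15 may give poor facial selectivity in the protonation that sets C10, since it rests on substrate control alone. The fallback sets out from 27. The same copper hydride reduction run with PhMe2SiH and no alcohol traps the enolate as the dimethylphenylsilyl enol ether of 28 (C5–OSiMe2Ph, C5=C10) F3, which is isolated. F3 is then protonated under catalyst control (a BINOL-derived N-triflyl thiophosphoramide with phenol as the stoichiometric proton source, the antipode of the catalyst chosen for β-face delivery), and the route is rejoined at 28.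

Step 19 may suffer from slow carbopalladation at the fully substituted enone β-carbon, with simple reduction of the alkenyl bromide competing. The fallback sets out from 32 and replaces the organopalladium pathway by a tin hydride radical cyclisation (Bu3SnH, AIBN, benzene, 80 °C, slow addition). The alkenyl radical adds 6-exo to C5 from the α face and the resulting α-keto radical is reduced, so the route is rejoined directly at 33; this way makes no further compound: none F0.

**Further compounds**
F1 | step 13 | methyl (S)-5-[chlorobis(cyclopentadienyl)zirconio]-3-methylpentanoate | COC(=O)C[C@H](C)CC[Zr](Cl)(C1C=CC=C1)C1C=CC=C1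
F2 | step 13 | methyl (3R)-5-{(1S,6R)-1,6-dimethyl-3-[(trimethylsilyl)oxy]cyclohex-2-en-1-yl}-3-methylpentanoate | C[C@@H]1CCC(O[Si](C)(C)C)=C[C@@]1(C)CC[C@@H](C)CC(=O)OC
F3 | step 15 | dimethylphenylsilyl enol ether of 28 (C5–OSiMe2Ph, C5=C10) | C[C@@H]1CCC(O[Si](C)(C)c2ccccc2)=C(C[C@H](OCOC)[C@@H](OCOC)C(Br)=C)[C@@]1(C)CC[C@@H](C)CC(=O)OC
F0 | step 19 | none | none
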